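The route rests on cutting the O1–C8a bond of ring C, so that ring A enters with four oxygens and a hydrogen at the future C8a. The feature used is the pair of adjacent hydroxyls on C5 and C6 of ring A. Two-electron oxidation turns them into an ortho-quinone whose only hydrogen-bearing carbon, C8a, is the acceptor terminus of the C5 enone and is also conjugated to the C4 ketone. In a single operation the catechol is oxidised, the enol oxygen at C2 adds to C8a, and a proton shift re-aromatises ring A, now fused to the closed pyranone. The substrate is an open-chain 1,3-diketone linking a 2,3-dihydroxy-4,5-dimethoxyphenyl ring to an O-benzyl isovanilloyl group.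

Key step: step 6

Remark: the 1,3-diketones are drawn in the diketo form although they should exist largely as chelated enols. Flavone numbering (O1, C2–C4, C4a, C5–C8, C8a) is also used for the atoms of the open-chain precursor that become ring C and ring A.

Step 1
Reactants: 1 1,2,3,4-tetramethoxybenzene
Product: 3 2-hydroxy-3,4,5-trimethoxyacetophenone, via 2,3,4,5-tetramethoxyacetophenone 2 (not isolated)
Conditions: AcCl (1.2 equiv), AlCl3 (2.5 equiv), CH2Cl2, 0 °C to 40 °C; then ice/aq. HCl
Reagents that add atoms: acetyl chloride, CC(=O)Cl
Why: Friedel–Crafts acylation can only take place at the two equivalent free positions of the symmetric arene, and the aluminium-bound ketone should then lose the methyl of the flanking 2-methoxy group by chloride attack inside the six-membered chelate (chelation-controlled ortho-demethylation), leaving the three remote ethers intact.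

Step 2
Reactants: 3 2-hydroxy-3,4,5-trimethoxyacetophenone
Product: 4 2,3-dihydroxy-4,5-dimethoxyacetophenone
Conditions: AlBr3 (3 equiv), MeCN, 0 °C to rt; then 2 M HCl, 50 °C
Reagents that add atoms: none
Why: Chelation-assisted Lewis-acid ether cleavage, in which the aluminium phenoxide at O2 binds the neighbouring 3-methoxy oxygen in a five-membered ring so that bromide removes that methyl group (SN2 at carbon) in preference to the 4- and 5-methoxy groups, which have no adjacent aluminium alkoxide.

Step 3
Reactants: 5 isovanillic acid (3-hydroxy-4-methoxybenzoic acid)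
Product: 6 3-benzyloxy-4-methoxybenzoic acid
Conditions: BnBr (1.5 equiv), NaOH (3.5 equiv), EtOH–H2O, reflux; then aq. HCl to pH 2
Reagents that add atoms: benzyl bromide, BrCc1ccccc1
Why: Williamson ether synthesis on the dianion, whose phenoxide is the more nucleophilic oxygen in aqueous ethanol, with any benzyl ester formed alongside being saponified by the excess hydroxide at reflux.

Step 4
Reactants: 6 3-benzyloxy-4-methoxybenzoic acid
Product: 7 3-benzyloxy-4-methoxybenzoyl chloride
Conditions: (COCl)2 (1.5 equiv), DMF (cat.), CH2Cl2, 0 °C to rt; evaporated and used crude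
Reagents that add atoms: oxalyl chloride, O=C(Cl)C(=O)Cl
Why: Acid chloride formation through the chloroiminium species generated from DMF and oxalyl chloride, conditions to which the benzyl and methyl aryl ethers are inert.

Step 5
Reactants: 4 2,3-dihydroxy-4,5-dimethoxyacetophenone; 7 3-benzyloxy-4-methoxybenzoyl chloride
Product: 8 1-(3-benzyloxy-4-methoxyphenyl)-3-(2,3-dihydroxy-4,5-dimethoxyphenyl)propane-1,3-dione
Conditions: 4, LiN(SiMe3)2 (4.2 equiv), THF, −78 to −20 °C; then 7 (1.0 equiv), −78 °C to rt, Ar; cold degassed aq. HCl to pH 3–4
Reagents that add atoms: none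
Why: Crossed Claisen-type C-aroylation of a ketone lithium enolate within a polyanion, where the enolate carbon should be far more nucleophilic than the aggregated lithium phenoxides and the fourth equivalent of base converts the product into its unreactive diketonate so that only one aroyl group is transferred.

Step 6
Reactants: 8 1-(3-benzyloxy-4-methoxyphenyl)-3-(2,3-dihydroxy-4,5-dimethoxyphenyl)propane-1,3-dione
Product: 11 3'-benzyloxy-5,6-dihydroxy-7,8,4'-trimethoxyflavone, via 3-acyl-5,6-dimethoxy-1,2-benzoquinone 9 (not isolated), via 8a-H dienone adduct 10 (not isolated)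
Conditions: o-chloranil (1.0 equiv), dry CH2Cl2 (0.01 M), −40 °C to rt, Ar, dark
Reagents that add atoms: none
Why: Proposed new method: o-chloranil should remove two hydrogens from the catechol of 8 to give the 3-acyl ortho-quinone 9, whose only hydrogen-bearing ring carbon C8a is the β-position of a C4a=C8a bond activated by both the C5 quinone carbonyl and the C4 ketone; the chelated enol oxygen on C2 adds there to give dienone 10, and a proton shift from C8a to O6, relayed by the tetrachlorocatechol formed, re-aromatises ring A as catechol 11. The closest known reaction type is the oxidative cyclisation of 2-hydroxybenzophenones carrying a hydroquinone ring, where a phenol oxygen adds conjugately to the derived quinone to give a xanthone; here an enol oxygen and an ortho-quinone play those parts. Ring C closes as a 6-endo-trig oxa-Michael addition, the attacked C4a=C8a bond lying inside the new six-membered ring. No stereocentre remains, because the sp3 C8a of 10 is planarised on aromatisation. The step must join O1 to C8a and must not let the 2-hydroxyl of the catechol ring (the future O5) condense with the diketone carbonyl, which would lead to the 5-deoxy 8-hydroxy-6,7-dimethoxyflavone skeleton; this is secured because oxidation turns that oxygen into a quinone carbonyl, because 1,2-addition of the enol oxygen to this carbonyl is reversible and cannot aromatise whereas the conjugate adduct aromatises irreversibly, and because neither strong acid nor heat is present to dehydrate unoxidised 8. One equivalent of oxidant should suffice, since any flavone quinone formed from 11 re-oxidises remaining 8 and is thereby returned to 11, and high dilution disfavours intermolecular addition of the diketone carbon to 9.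

Step 7
Reactants: 11 3'-benzyloxy-5,6-dihydroxy-7,8,4'-trimethoxyflavone
Product: 12 5,6,3'-trihydroxy-7,8,4'-trimethoxyflavone
Conditions: H2 (1 atm), Pd/C (10 wt% Pd), EtOAc–THF, rt
Reagents that add atoms: none
Why: Hydrogenolysis of the benzyl aryl ether on palladium should be much faster than reduction of the vinylogous-ester C2=C3 bond of the flavone, and the methyl ethers and the catechol are inert.

Compound list
1 | 1,2,3,4-tetramethoxybenzene | COc1ccc(OC)c(OC)c1OC | starting material
2 | 2,3,4,5-tetramethoxyacetophenone | CC(=O)c1cc(OC)c(OC)c(OC)c1OC | intermediate (not isolated)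
3 | 2-hydroxy-3,4,5-trimethoxyacetophenone | CC(=O)c1cc(OC)c(OC)c(OC)c1O | intermediate
4 | 2,3-dihydroxy-4,5-dimethoxyacetophenone | CC(=O)c1cc(OC)c(OC)c(O)c1O | intermediate
5 | isovanillic acid (3-hydroxy-4-methoxybenzoic acid) | COc1ccc(C(=O)O)cc1O | starting material
6 | 3-benzyloxy-4-methoxybenzoic acid | COc1ccc(C(=O)O)cc1OCc1ccccc1 | intermediate
7 | 3-benzyloxy-4-methoxybenzoyl chloride | COc1ccc(C(=O)Cl)cc1OCc1ccccc1 | intermediate
8 | 1-(3-benzyloxy-4-methoxyphenyl)-3-(2,3-dihydroxy-4,5-dimethoxyphenyl)propane-1,3-dione | COc1ccc(C(=O)CC(=O)c2cc(OC)c(OC)c(O)c2O)cc1OCc1ccccc1 | intermediate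
9 | 1-(3-benzyloxy-4-methoxyphenyl)-3-(4,5-dimethoxy-2,3-dioxocyclohexa-4,6-dien-1-yl)propane-1,3-dione (3-acyl-5,6-dimethoxy-1,2-benzoquinone) | COc1ccc(C(=O)CC(=O)C2=CC(OC)=C(OC)C(=O)C2=O)cc1OCc1ccccc1 | intermediate (not isolated)
10 | 2-(3-benzyloxy-4-methoxyphenyl)-5-hydroxy-7,8-dimethoxy-8aH-chromene-4,6-dione (racemic at C8a, centre lost on aromatisation) | COC1=C(OC)C(=O)C(O)=C2C(=O)C=C(c3ccc(OC)c(OCc4ccccc4)c3)OC12 | intermediate (not isolated)
11 | 3'-benzyloxy-5,6-dihydroxy-7,8,4'-trimethoxyflavone | COc1ccc(-c2cc(=O)c3c(O)c(O)c(OC)c(OC)c3o2)cc1OCc1ccccc1 | intermediate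
12 | 5,6,3'-trihydroxy-7,8,4'-trimethoxyflavone | COc1ccc(-c2cc(=O)c3c(O)c(O)c(OC)c(OC)c3o2)cc1O | target

Total step count: 7
Longest linear sequence: 5 steps (steps 1, 2, 5, 6, 7; the branch through steps 3, 4, 5, 6, 7 is equally long)

Steps most likely to fail

Step 6. The acyl ortho-quinone may be consumed by intermolecular conjugate addition of the diketone carbon of a second molecule before the enol oxygen closes ring C. The neutral enol may add too slowly. The electron-rich product may be over-oxidised and degrade. The fallback uses known chemistry and carries all five ring A oxygens from the start, so that O1 is formed by ordinary cyclodehydration. It sets out from acid chloride 7 and comes back to the route at target 12. Purchased 2-hydroxy-3,4,5,6-tetramethoxyacetophenone F1 would be C-aroylated with 7 (LiN(SiMe3)2, 3 equiv, THF, −78 °C to rt) to give 1-(3-benzyloxy-4-methoxyphenyl)-3-(2-hydroxy-3,4,5,6-tetramethoxyphenyl)propane-1,3-dione F2. Acid cyclodehydration (H2SO4 cat., AcOH, 80 °C) should then give 3'-benzyloxy-5,6,7,8,4'-pentamethoxyflavone F3. Treatment with AlBr3 in MeCN should remove the 5-methyl group through the C4 carbonyl chelate, the 6-methyl group next to the aluminium phenoxide so formed, and the benzyl group, giving 12 directly.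

Step 5. Aroyl transfer may go to the catecholate oxygens instead of the enolate carbon, and the polyanion may suffer oxidative degradation. The fallback sets out from ketone 4 and acid chloride 7 and comes back at diketone 8. Exhaustive O-aroylation (7, 2.2 equiv, pyridine, DMAP cat., rt) would give 2,3-bis(3-benzyloxy-4-methoxybenzoyloxy)-4,5-dimethoxyacetophenone F4. Baker–Venkataraman rearrangement (KOtBu, THF, 0 °C to rt) should shift the 2-O-aroyl group onto the acetyl carbon to give 3-[3-(3-benzyloxy-4-methoxyphenyl)-3-oxopropanoyl]-2-hydroxy-5,6-dimethoxyphenyl 3-benzyloxy-4-methoxybenzoate F5. Methanolysis of the remaining aryl ester (K2CO3, degassed MeOH, rt, Ar; mild acid work-up) should then give 8.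

Step 2. Site control in the second ether cleavage may be lost, through attack at the 4-methoxy group para to the carbonyl or removal of more than one methyl group. The fallback installs the C3 oxygen by C–H functionalisation instead of ether cleavage. It does not branch from a route intermediate: compounds 1 to 3 are replaced by purchased 2-hydroxy-4,5-dimethoxyacetophenone F6, and the route is rejoined at compound 4. Duff formylation (hexamethylenetetramine, CF3CO2H, 90 °C; then aq. HCl) can only occur at C3, the one free position ortho to the phenol, and should give 3-acetyl-2-hydroxy-5,6-dimethoxybenzaldehyde F7. Dakin oxidation (H2O2, aq. NaOH, 0 °C to rt; then acid) should convert the formyl group, which reacts faster than the acetyl group, into the hydroxyl of 4.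

Further compounds
F1 | step 6 | 2-hydroxy-3,4,5,6-tetramethoxyacetophenone (purchased) | CC(=O)c1c(O)c(OC)c(OC)c(OC)c1OC
F2 | step 6 | 1-(3-benzyloxy-4-methoxyphenyl)-3-(2-hydroxy-3,4,5,6-tetramethoxyphenyl)propane-1,3-dione | COc1ccc(C(=O)CC(=O)c2c(O)c(OC)c(OC)c(OC)c2OC)cc1OCc1ccccc1
F3 | step 6 | 3'-benzyloxy-5,6,7,8,4'-pentamethoxyflavone | COc1ccc(-c2cc(=O)c3c(OC)c(OC)c(OC)c(OC)c3o2)cc1OCc1ccccc1
F4 | step 5 | 2,3-bis(3-benzyloxy-4-methoxybenzoyloxy)-4,5-dimethoxyacetophenone | CC(=O)c1cc(OC)c(OC)c(OC(=O)c2ccc(OC)c(OCc3ccccc3)c2)c1OC(=O)c1ccc(OC)c(OCc2ccccc2)c1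
F5 | step 5 | 3-[3-(3-benzyloxy-4-methoxyphenyl)-3-oxopropanoyl]-2-hydroxy-5,6-dimethoxyphenyl 3-benzyloxy-4-methoxybenzoate | COc1ccc(C(=O)CC(=O)c2cc(OC)c(OC)c(OC(=O)c3ccc(OC)c(OCc4ccccc4)c3)c2O)cc1OCc1ccccc1
F6 | step 2 | 2-hydroxy-4,5-dimethoxyacetophenone (purchased) | CC(=O)c1cc(OC)c(OC)cc1O
F7 | step 2 | 3-acetyl-2-hydroxy-5,6-dimethoxybenzaldehyde | CC(=O)c1cc(OC)c(OC)c(C=O)c1O
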